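The rate constants stand for no real mixture, and the outcome is calculated.

Slowness was what I looked for first in these set-ups, so I counted turnovers.

| setting | oak | larch | elm |
|---|---|---|---|
| substrate | 0.10 M (fed, over 6.40 h) | 0.10 M | 0.10 M |
| enzyme | 2.8 µM | 2.8 µM | 2.8 µM |
| time | 8.0 h |  | 8.0 h |
| remark | a stirred flask in which substrate is dosed at a steady rate over 6.40 h without added volume, worked up at 8.0 h | one stirred flow tank at steady state, fed with the mixture as stated, mean residence time 8.0 h | everything together in a closed stirred flask, run for 8.0 h |

    substrate + enzyme → product + enzyme, rate k1*[substrate]^1.5*[enzyme]/(1 + ([substrate]/Kh1)^1.5) (Kh1 = 14 mM, k1 = 46000 M⁻¹·⁵ min⁻¹)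
    enzyme + product → spent catalyst (k2 = 0.014 M⁻¹ min⁻¹)

- order of the set-ups by the amount of product at the outlet or at the end, in percent of the substrate put in, highest first (oak / larch / elm)
- amount of product at the outlet or at the end, in percent of the substrate put in, oak
- amount of product at the outlet or at the end, in percent of the substrate put in, larch
- amount of product at the outlet or at the end, in percent of the substrate put in, elm

- the stated concentrations are those of everything mixed, before any reaction; amounts are the same in each set-up
- the feed brings no volume worth counting
- run time (oak): 8.0 h

The charge asks much of little enzyme: 0.10 M of substrate on 2.8 µM of enzyme meant 35700 turnovers per enzyme. But the first rate law goes flat above Kh, so each enzyme has a top speed of 76.2 min⁻¹. Top speed times 8.0 h, divided by the turnovers asked, came to 102 %. I called this ratio the turnover budget: the highest yield the enzyme charge can pay for in that time, since the rate cannot pass top speed times [enzyme].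

So the budget stood about level with the whole charge, and a loss of speed beyond the narrow gap between them had to show in the yield. The second step loses speed: at a given [product] it is pseudo-first-order in enzyme, and with [product] at the whole charge the enzyme's half-life is 8.25 h, about as long as the run. The vessels lose speed differently: oak receives its substrate gradually, larch works at its outlet [substrate], and elm starts with the whole charge. So I committed to yields below the budget, with elm highest.

The forecast gave elm > oak > larch, with 66.5 % for oak, 60.3 % for larch and 79.7 % for elm, reasoning that “all set-ups run near capacity while product slowly kills the enzyme”.

The simulation gave elm > oak > larch: 66.8 % for oak, 60.3 % for larch and 79.9 % for elm, each below the budget. In elm the first step had 24 % of its turnover up to 8.00 h behind it after 1.60 h, and the second step ran alongside it, with spent catalyst at 7.63 % of the catalyst charged after 4.00 h. At 8.00 h elm held 74.4 % of the catalyst charged as enzyme and 25.6 % as spent catalyst, with 20.1 % of the substrate left.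

Elm's neighbour, the same closed flask and time with 7.0 × 10⁻⁷ M of enzyme, a quarter of elm's enzyme charge, had a budget of 25.6 %. The computed yield was 23.4 %, with 92.3 % of its catalyst charge still standing as enzyme at 8.00 h.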